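The plan cuts the dihydrofuran ring from the six-membered carbocycle at its two anchoring bonds, C3a–C3 (ring carbon to CH2) and C7a–O1 (ring carbon to oxygen). These bonds sit on neighbouring ring carbons, and C7a lies beside the acyl-bearing C7. This matches the ortho C–H/ipso C–I pattern of an aryl iodide carrying an ortho isobutyryl group. A single palladium/norbornene annulation with an enantiopure terminal epoxide makes both bonds and closes the ring. Because the oxirane opens only at its CH2 end, the C2 configuration is inherited. The precursor is 2,4-bis(benzyloxy)-6-iodophenyl isopropyl ketone. Deprotection and geminal diprenylation at C5 then dearomatise the ring to the target.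

Key step: step 5

Assumption: the target is one tautomer of an enolised beta-triketone. On acidification the last product is taken to settle as the drawn (Z)-enol, with its OH hydrogen-bonded to the C6 carbonyl, so no step sets the enol geometry. Bicyclic compounds are numbered as 2,3-dihydro-1-benzofurans (O1, C2, C3, C3a, C4–C7, C7a).

Step 1
Reactants: 1 5-iodoresorcinol
Product: 2 1,3-bis(benzyloxy)-5-iodobenzene
Conditions: BnBr (2.3 equiv), K2CO3 (3 equiv), DMF, rt to 50 °C
Reagents that add atoms: benzyl bromide, BrCc1ccccc1
Why: Williamson etherification of both phenoxides with a benzylic halide is routine and leaves the aryl iodide alone, and benzyl is chosen because it should survive cold Lewis acid, hot carbonate and palladium catalysis yet leaves by hydrogenolysis before any alkene is present.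

Step 2
Reactants: 2 1,3-bis(benzyloxy)-5-iodobenzene; 3 isobutyryl chloride
Product: 4 1-[2,4-bis(benzyloxy)-6-iodophenyl]-2-methylpropan-1-one
Conditions: SnCl4 (1.2 equiv), CH2Cl2, −20 to 0 °C; ice-water quench
Reagents that add atoms: none
Why: Friedel–Crafts acylation should go para to one benzyloxy group and ortho to the other (and to iodine), as is usual for 3,5-dialkoxyhalobenzenes, because the site between the two ethers is more crowded, the first acyl group stops a second acylation, the C–I carbon is meta to both oxygens and so not prone to ipso attack, and SnCl4 below 0 °C is mild towards aryl benzyl ethers.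

Step 3
Reactants: 5 methyl (S)-glycidate
Product: 7 (S)-2-(oxiran-2-yl)propan-2-ol, via epoxy ketone 6 (not isolated)
Conditions: MeMgBr (2.2 equiv), THF, −78 to −20 °C; sat. aq NH4Cl; CH2Cl2 extraction, careful concentration, used crude
Reagents that add atoms: methylmagnesium bromide, C[Mg]Br
Why: Double Grignard addition to the ester outruns uncatalysed oxirane opening at low temperature, and since no bond to the stereocentre is made or broken the (S) configuration of the chiral-pool ester is carried into 7.

Step 4
Reactants: 7 (S)-2-(oxiran-2-yl)propan-2-ol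
Product: 8 (S)-triethyl{[2-(oxiran-2-yl)propan-2-yl]oxy}silane
Conditions: TESOTf (1.2 equiv), 2,6-lutidine (2 equiv), CH2Cl2, −78 to 0 °C
Reagents that add atoms: triethylsilyl trifluoromethanesulfonate, CC[Si](CC)(CC)OS(=O)(=O)C(F)(F)F
Why: Silylation of a tertiary alcohol with a silyl triflate and a hindered pyridine base is standard and spares the oxirane at low temperature, and capping the hydroxyl removes the alkoxide that could start a Payne rearrangement or bind palladium under the basic conditions of step 5.

Step 5
Reactants: 4 1-[2,4-bis(benzyloxy)-6-iodophenyl]-2-methylpropan-1-one; 8 (S)-triethyl{[2-(oxiran-2-yl)propan-2-yl]oxy}silane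
Product: 9 (S)-1-[4,6-bis(benzyloxy)-2-{2-[(triethylsilyl)oxy]propan-2-yl}-2,3-dihydro-1-benzofuran-7-yl]-2-methylpropan-1-one
Conditions: Pd(OAc)2 (10 mol %), XPhos (20 mol %), isopropyl bicyclo[2.2.1]hept-5-ene-2-carboxylate (50 mol %), Cs2CO3 (2 equiv), 8 (2 equiv), DMF, 90 °C, argon
Reagents that add atoms: none
Why: Zerovalent palladium generated in situ adds into the C–I bond of 4, the norbornene inserts, and carbonate-assisted metalation of the one free ortho C–H (the carbon between iodine and a benzyloxy group) gives a five-membered palladacycle in which divalent palladium is held by that aryl carbon and a norbornyl carbon. This electron-rich metallacycle attacks the unsubstituted CH2 of epoxide 8 in SN2 fashion to reach tetravalent palladium, and C(sp2)–C(sp3) reductive elimination forms the future C3a–C3 bond. With both ortho positions now filled the norbornene leaves by beta-carbon elimination, the tethered secondary alkoxide binds the metal in a six-membered oxapalladacycle, and C(sp2)–O reductive elimination at the former C–I carbon closes the five-membered dihydrofuran (C7a–O1) and regenerates zerovalent palladium. The closest known reaction type is the Catellani-type annulation of ortho-substituted aryl iodides with terminal epoxides to 2,3-dihydrobenzofurans, which passes on the configuration of enantioenriched epoxides. No stereocentre is created: C2 comes from 8, only the CH2–O bond of the oxirane breaks, and the priority order at C2 is unchanged, so it stays (S). The step needs single ortho alkylation, terminal epoxide opening and C–O rather than beta-hydride termination; the isobutyryl group blocks the second ortho site and makes the ipso carbon electron-poor enough for fast C–O elimination, the CMe2OSiEt3 group shields the internal epoxide carbon, and the bulky biaryl phosphine disfavours beta-hydride loss.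

Step 6
Reactants: 9 (S)-1-[4,6-bis(benzyloxy)-2-{2-[(triethylsilyl)oxy]propan-2-yl}-2,3-dihydro-1-benzofuran-7-yl]-2-methylpropan-1-one
Product: 11 (S)-1-[4,6-dihydroxy-2-(2-hydroxypropan-2-yl)-2,3-dihydro-1-benzofuran-7-yl]-2-methylpropan-1-one, via silylated diphenol 10 (not isolated)
Conditions: H2 (1 atm), 10% Pd/C, EtOAc–MeOH, rt; filter; then 1 M aq HCl, rt
Reagents that add atoms: none
Why: Catalytic hydrogenolysis cleaves the two aryl benzyl ethers while the hindered, strongly conjugated aryl ketone and the non-benzylic C2–O1 bond are left alone, mild acid solvolysis then removes the triethylsilyl ether without disturbing the tertiary alcohol or C2, and doing both before prenylation avoids any alkene reduction.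

Step 7
Reactants: 11 (S)-1-[4,6-dihydroxy-2-(2-hydroxypropan-2-yl)-2,3-dihydro-1-benzofuran-7-yl]-2-methylpropan-1-one; 12 prenyl bromide
Product: 14 garcinielliptone HD [(2S,7Z)-7-(1-hydroxy-2-methylpropylidene)-2-(2-hydroxypropan-2-yl)-5,5-bis(3-methylbut-2-en-1-yl)-2,3-dihydro-1-benzofuran-4,6(5H,7H)-dione], via monoprenyl phenol 13 (not isolated)
Conditions: 12 (2.5 equiv), KOH (3 equiv, 2 M aq), 0 °C to rt; then 1 M HCl to pH 2–3
Reagents that add atoms: none
Why: This is an alkylative dearomatisation of an acylphloroglucinol in which water solvates the phenoxide oxygens so the soft allylic bromide is taken up at carbon, C5 is the only unsubstituted ring carbon and is flanked by both phenoxides, and after the first prenylation the same carbon reacts again to give the quaternary centre and a stabilised beta-triketone enolate that resists further alkylation, C2 being untouched.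

Compound list
1 | 5-iodoresorcinol (5-iodobenzene-1,3-diol) | Oc1cc(O)cc(I)c1 | starting material
2 | 1,3-bis(benzyloxy)-5-iodobenzene | Ic1cc(OCc2ccccc2)cc(OCc2ccccc2)c1 | intermediate
3 | isobutyryl chloride | CC(C)C(Cl)=O | starting material
4 | 1-[2,4-bis(benzyloxy)-6-iodophenyl]-2-methylpropan-1-one | CC(C)C(=O)c1c(I)cc(OCc2ccccc2)cc1OCc1ccccc1 | intermediate
5 | methyl (S)-glycidate [methyl (2S)-oxirane-2-carboxylate] | O1[C@H](C(=O)OC)C1 | starting material
6 | 1-[(2S)-oxiran-2-yl]ethan-1-one | O1[C@H](C(C)=O)C1 | intermediate
7 | (S)-2-(oxiran-2-yl)propan-2-ol | O1[C@H](C(C)(C)O)C1 | intermediate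
8 | (S)-triethyl{[2-(oxiran-2-yl)propan-2-yl]oxy}silane | O1[C@H](C(C)(C)O[Si](CC)(CC)CC)C1 | intermediate
9 | (S)-1-[4,6-bis(benzyloxy)-2-{2-[(triethylsilyl)oxy]propan-2-yl}-2,3-dihydro-1-benzofuran-7-yl]-2-methylpropan-1-one | O1[C@H](C(C)(C)O[Si](CC)(CC)CC)Cc2c(OCc3ccccc3)cc(OCc3ccccc3)c(C(=O)C(C)C)c12 | intermediate
10 | (S)-1-[4,6-dihydroxy-2-{2-[(triethylsilyl)oxy]propan-2-yl}-2,3-dihydro-1-benzofuran-7-yl]-2-methylpropan-1-one | O1[C@H](C(C)(C)O[Si](CC)(CC)CC)Cc2c(O)cc(O)c(C(=O)C(C)C)c12 | intermediate
11 | (S)-1-[4,6-dihydroxy-2-(2-hydroxypropan-2-yl)-2,3-dihydro-1-benzofuran-7-yl]-2-methylpropan-1-one | O1[C@H](C(C)(C)O)Cc2c(O)cc(O)c(C(=O)C(C)C)c12 | intermediate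
12 | prenyl bromide (1-bromo-3-methylbut-2-ene) | CC(C)=CCBr | starting material
13 | (S)-1-[4,6-dihydroxy-2-(2-hydroxypropan-2-yl)-5-(3-methylbut-2-en-1-yl)-2,3-dihydro-1-benzofuran-7-yl]-2-methylpropan-1-one | O1[C@H](C(C)(C)O)Cc2c(O)c(CC=C(C)C)c(O)c(C(=O)C(C)C)c12 | intermediate
14 | garcinielliptone HD, (2S,7Z)-7-(1-hydroxy-2-methylpropylidene)-2-(2-hydroxypropan-2-yl)-5,5-bis(3-methylbut-2-en-1-yl)-2,3-dihydro-1-benzofuran-4,6(5H,7H)-dione | CC(C)=CCC1(CC=C(C)C)C(=O)C2=C(O[C@H](C(C)(C)O)C2)/C(=C(/O)C(C)C)C1=O | target

Total step count: 7. Longest linear sequence: 5 steps (1, 2, 5, 6, 7, or equally 3, 4, 5, 6, 7).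

Steps most likely to fail

Step 5.
- **What may go wrong:** C–H palladation beside the benzyloxy group may be slow. The norbornyl–palladium bond may add to the neighbouring ketone. Beta-hydride elimination from the palladium alkoxide (ipso reduction) may outrun the annulation.
- **Fallback:** it sets out from 4 and returns at 11. It makes the ring by epoxide opening instead of aryl C–O coupling.
- **Hydroxylation:** copper-catalysed hydroxylation of the C–I bond (CuI, 1,10-phenanthroline, KOH, DMSO–H2O, 100 °C) should give the phenol 1-[2,4-bis(benzyloxy)-6-hydroxyphenyl]-2-methylpropan-1-one F1.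
- **Prenylation:** ortho C-alkylation of its tight sodium phenoxide ion pair with 12 (NaH, toluene) should give 1-[4,6-bis(benzyloxy)-2-hydroxy-3-(3-methylbut-2-en-1-yl)phenyl]-2-methylpropan-1-one F2.
- **Epoxidation and closure:** Shi epoxidation uses the D-fructose-derived ketone, KHSO5 as its triple salt 2KHSO5·KHSO4·K2SO4, K2CO3 buffer and MeCN–dimethoxymethane–H2O at 0 °C. It should give 1-[4,6-bis(benzyloxy)-3-{[(2R)-3,3-dimethyloxiran-2-yl]methyl}-2-hydroxyphenyl]-2-methylpropan-1-one F3. The only free phenoxide opens this epoxide 5-exo at the secondary carbon with inversion, giving (S)-1-[4,6-bis(benzyloxy)-2-(2-hydroxypropan-2-yl)-2,3-dihydro-1-benzofuran-7-yl]-2-methylpropan-1-one F4.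
- **Return:** hydrogenolysis (H2, Pd/C) then gives 11.

Step 7.
- **What may go wrong:** O-prenylation, arrest after the first alkylation, hydrolysis of the allylic bromide, or attack through C3a or C7 may erode the gem-dialkylation.
- **Fallback:** it sets out from 11 and returns at 14.
- **Allylation:** a Tsuji–Trost double allylation (allyl methyl carbonate, Pd(PPh3)4, THF) makes O-allylation reversible. Material should therefore drain to carbon and give (2S,7Z)-5,5-diallyl-7-(1-hydroxy-2-methylpropylidene)-2-(2-hydroxypropan-2-yl)-2,3-dihydro-1-benzofuran-4,6(5H,7H)-dione F5.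
- **Return:** double cross-metathesis with 2-methylbut-2-ene (second-generation Grubbs catalyst, CH2Cl2, 40 °C) converts both allyl groups into prenyl groups.

Step 2.
- **What may go wrong:** chelation-assisted loss of the benzyl ether next to the new carbonyl, or acylation between the two ethers, may lower the return.
- **Fallback:** it sets out from 1 and returns at 4 by reversing the order of events.
- **Acylation:** acylation of the free resorcinol (isobutyric acid, BF3·OEt2, 80 °C) goes para to one hydroxyl, as with other 5-substituted resorcinols. It should give 1-(2,4-dihydroxy-6-iodophenyl)-2-methylpropan-1-one F6.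
- **Return:** double benzylation (BnBr, K2CO3, DMF, 60 °C) then gives 4.

Further compounds
F1 | step 5 | 1-[2,4-bis(benzyloxy)-6-hydroxyphenyl]-2-methylpropan-1-one | CC(C)C(=O)c1c(O)cc(OCc2ccccc2)cc1OCc1ccccc1
F2 | step 5 | 1-[4,6-bis(benzyloxy)-2-hydroxy-3-(3-methylbut-2-en-1-yl)phenyl]-2-methylpropan-1-one | CC(C)C(=O)c1c(O)c(CC=C(C)C)c(OCc2ccccc2)cc1OCc1ccccc1
F3 | step 5 | 1-[4,6-bis(benzyloxy)-3-{[(2R)-3,3-dimethyloxiran-2-yl]methyl}-2-hydroxyphenyl]-2-methylpropan-1-one | CC(C)C(=O)c1c(O)c(C[C@H]2OC2(C)C)c(OCc2ccccc2)cc1OCc1ccccc1
F4 | step 5 | (S)-1-[4,6-bis(benzyloxy)-2-(2-hydroxypropan-2-yl)-2,3-dihydro-1-benzofuran-7-yl]-2-methylpropan-1-one | O1[C@H](C(C)(C)O)Cc2c(OCc3ccccc3)cc(OCc3ccccc3)c(C(=O)C(C)C)c12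
F5 | step 7 | (2S,7Z)-5,5-diallyl-7-(1-hydroxy-2-methylpropylidene)-2-(2-hydroxypropan-2-yl)-2,3-dihydro-1-benzofuran-4,6(5H,7H)-dione | C=CCC1(CC=C)C(=O)C2=C(O[C@H](C(C)(C)O)C2)/C(=C(/O)C(C)C)C1=O
F6 | step 2 | 1-(2,4-dihydroxy-6-iodophenyl)-2-methylpropan-1-one | CC(C)C(=O)c1c(I)cc(O)cc1O
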